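(The runs come from a simulation for an exercise; the scatter is artificial.)

If every product costs one second substrate, then second substrate, charged at 0.60 equiv on starting material, is the limiting reagent of the alder flask, and its balance is the line to write.

in all of them: starting material 47 mM; temperature 37 °C

| flask | second substrate | free enzyme | remark | time |
|---|---|---|---|---|
| alder | 0.60 equiv | 0.0029 mol% | the very flask that is asked about, followed so far |  |
| larch | 0.60 equiv | 0.0058 mol% | run made earlier |  |
| flask | 0.600 equiv | 0.0029 mol% |  | 3.0 h |

alder run (percent of the starting material charged): time / h: product / % = 0.250: 18.5; 0.500: 30.4; 1.33: 44.5; 3.00: 49.1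

larch run (percent of the starting material charged): time / min: product / % = 10.0: 24.4; 25.0: 41.1; 50.0: 50.6; 80.0: 54.7

(scatter of a reading: 0.3 percentage points)

- beta: at 3.0 h add second substrate, 50.0% of the amount charged, then wait 3.0 h
- theta: at 3.0 h raise the temperature by 10 K, then wait 3.0 h
- eta: at 3.0 h take out 90% of the product then present, then wait 3.0 h
- zeta: change nothing and wait 3.0 h more
- epsilon: at 3.0 h add free enzyme, 100% of the amount charged, then wait 3.0 h

- product, in percent of the starting material first charged, at 3.0 h
- what to do for the largest gain in product; "none" if nothing gains more than 2 percentage points (beta / theta / eta / zeta / epsilon / none)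
- product present, with what was taken out counted in, in percent of the starting material first charged, after theta
- product present, with what was taken out counted in, in percent of the starting material first charged, after eta

- what is taken out of product is counted as made
- additions bring no volume worth counting
- the earlier runs do not show what temperature does; that part of a forecast is a guess

Alder's last reading, 49.1% at 3.00 h, has used 81.8% of the second substrate charged, yet alder has nearly stopped climbing. Larch's last reading, scaled by its loading, is worth 2.67 h of alder's time, shorter than alder's 3.00 h, but larch reads 54.7%, more than alder. So we read the stall in alder as catalyst dying on the clock.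

Now the ladder for alder, taking the rate as first order in c(second substrate). On the first rung, the logarithm of charge over remainder climbs at 1.47 h⁻¹ up to the first reading, so at that pace second substrate halves in 0.470 h. Between the last two readings that climb has slowed to 0.211 h⁻¹, which gives a catalyst decay of 0.953 h⁻¹. The second rung is therefore a catalyst half-life of 0.727 h, longer than the first. The third rung is the look at 3.0 h, longer again, when on this reckoning alder keeps 5.72% of its activity and, by its last reading, 18.2% of its second substrate.

Alder's last reading gives 1.71 for what we call the reach of a dose, the natural logarithm of second substrate charged over second substrate left at that reading, a dose being the free enzyme charged. We commit to the reading itself for product at 3.0 h.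

The forecast gives 49.1% (range 48.7% to 49.5%), 50% after theta and 50.1% after eta, and picks epsilon, reasoning “the enzyme is dying, with a half-life of about 45 min”.

The alder flask gives 49.5%, 49.9% after theta and 50.3% after eta, and epsilon is best, gaining 7.8 percentage points, so the forecast held. At 3.0 h the flask holds 75.4% of its catalyst as spent catalyst A and 3.60% as free enzyme, forms that the reach does not name. A fresh equal dose of free enzyme, reckoned as two reaches, comes to 58.0%, a gain of 8.5 points against the computed 7.8 points.

    starting material + free enzyme ⇌ starting complex (K = 12.0 M⁻¹, k = 35300 M⁻¹ s⁻¹, Ea = 22.0 kJ mol⁻¹, ΔH = −20.0 kJ mol⁻¹)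
    2 starting complex → spent catalyst B (k = 351 M⁻¹ s⁻¹, Ea = 42.0 kJ mol⁻¹)
    ternary complex → free enzyme + product (k = 20.2 s⁻¹, Ea = 73.0 kJ mol⁻¹)
    free enzyme → unfolded enzyme (k = 5.22 × 10⁻⁵ s⁻¹, Ea = 212 kJ mol⁻¹)
    second substrate + starting complex ⇌ ternary complex (K = 83.0 M⁻¹, k = 1.40 × 10⁵ M⁻¹ s⁻¹, Ea = 31.0 kJ mol⁻¹, ΔH = 19.0 kJ mol⁻¹)
    free enzyme → spent catalyst A (k = 3.60 × 10⁻⁴ s⁻¹, Ea = 100 kJ mol⁻¹)
    (constants at 37 °C)

For the neighbour flask charged with 0.360 equiv of second substrate and the same dose of free enzyme, alder's reach gives 29.5% of product. The computed flask gives 31.2%.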